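**Retrosynthetic overview**
1. 24-Tetracosanolide ⇒ tetracosane-1,24-diol: the ring C–O bond is closed in the forward direction by an acceptorless dehydrogenative macrolactonisation. The diol is symmetric, so either CH2OH end can become the carbonyl.
2. Tetracosane-1,24-diol ⇒ C6 + C12 + C6: the C6–C7 and C18–C19 bonds come from one double copper-catalysed Grignard coupling of 1,12-dibromododecane with the alkoxide-masked Grignard reagent of 6-chlorohexan-1-ol.
3. Ring order: the only ring, the 25-membered lactone, is formed in the last step.

Assumption: the target has no stereocentre (it is achiral), so there is no enantiomer to select; and because the route has only two steps, both are ranked as the steps most likely to fail.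

**Route**

Step 1
Reactants: 1 6-chlorohexan-1-ol (2.6 equiv); 2 1,12-dibromododecane (1.0 equiv)
Product: 6 tetracosane-1,24-diol, via chloromagnesium 6-chlorohexan-1-olate 3 (not isolated), via 6-(chloromagnesiooxy)hexylmagnesium chloride 4 (not isolated), via chloromagnesium 18-bromooctadecan-1-olate 5 (not isolated)
Conditions: 1, iPrMgCl (1.0 equiv to 1), THF, −20 °C → rt; Mg turnings, THF, reflux, 3 h; then added to 2, Li2CuCl4 (5 mol%), THF/NMP, −10 °C → rt, 16 h; 1 M HCl; recrystallised from hot toluene
Reagents that add atoms: none
Why: Kochi–Schlosser copper-catalysed sp3–sp3 cross-coupling, in which the Normant-type Grignard reagent 4 (its hydroxyl masked in the flask as the magnesium alkoxide) displaces both primary bromides of 2 in turn through 5; no stereocentre is formed.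

Step 2
Reactants: 6 tetracosane-1,24-diol
Product: 9 24-tetracosanolide (oxacyclopentacosan-2-one), via 24-hydroxytetracosanal 7 (not isolated), via oxacyclopentacosan-2-ol 8 (not isolated)
Conditions: RuHCl(CO)[2-(tBu2PCH2)-6-(Et2NCH2)C5H3N] (5 mol%), KOtBu (4.8 mol%), degassed toluene, reflux, slow Ar sweep; 6 added over 20 h as a hot (85 °C) toluene solution by syringe pump (final 4 mM), then 6 h reflux
Reagents that add atoms: none
Why: Proposed new method: acceptorless dehydrogenative macrolactonisation, in which the dearomatised pincer complex RuH(CO)[2-(tBu2PCH)-6-(Et2NCH2)C5H3N] (formed in the flask, base-free once KOtBu is consumed) adds one O–H of 6 across the metal and the ligand arm, β-hydride elimination and H2 loss give hydroxy aldehyde 7, the far hydroxyl closes the strain-free 25-membered ring by C–O bond formation to lactol 8 (estimated effective molarity about 0.01–0.05 M, well above the sub-millimolar stationary diol concentration kept by slow addition), and 8, which is dehydrogenated more easily than a primary alcohol, is oxidised irreversibly to 9 with loss of a second H2 that the argon sweep removes; the closest known reaction type is ruthenium-pincer acceptorless dehydrogenative lactonisation of 1,4- to 1,6-diols and dehydrogenative polyesterification of long α,ω-diols, which I believe has not been shown to close a macrocycle; the transient lactol stereocentre becomes the carbonyl, so no stereocentre remains.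

**Compound list**
1 | 6-chlorohexan-1-ol | OCCCCCCCl | starting material
2 | 1,12-dibromododecane | BrCCCCCCCCCCCCBr | starting material
3 | chloromagnesium 6-chlorohexan-1-olate | ClCCCCCCO[Mg]Cl | intermediate
4 | 6-(chloromagnesiooxy)hexylmagnesium chloride | Cl[Mg]CCCCCCO[Mg]Cl | intermediate
5 | chloromagnesium 18-bromooctadecan-1-olate (product of the first coupling) | BrCCCCCCCCCCCCCCCCCCO[Mg]Cl | intermediate
6 | tetracosane-1,24-diol | OCCCCCCCCCCCCCCCCCCCCCCCCO | intermediate
7 | 24-hydroxytetracosanal | O=CCCCCCCCCCCCCCCCCCCCCCCCO | intermediate
8 | oxacyclopentacosan-2-ol (25-membered lactol, transient and racemic) | OC1CCCCCCCCCCCCCCCCCCCCCCCO1 | intermediate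
9 | 24-tetracosanolide (oxacyclopentacosan-2-one, achiral) | O=C1CCCCCCCCCCCCCCCCCCCCCCCO1 | target

**Totals**
Total step count: 2. Longest linear sequence: 2 steps.

**Steps most likely to fail and fallbacks**

Step 2 (the proposed new step) is the most likely to fail. The risks are:
- intermolecular esterification to the 50-membered diolide and linear oligoesters if ring closure of 7 is slower than expected;
- build-up of 7 or of the dialdehyde, followed by aldehyde decarbonylation that poisons the ruthenium catalyst;
- loss of the dilute catalyst to traces of air or water.

The fallback uses known chemistry only. It sets out from 6 and comes back to the route at 9. Diol 6 is monobrominated with 48% aqueous HBr in refluxing toluene, the monobromide being extracted continuously into the toluene layer, to give 24-bromotetracosan-1-ol F1. The remaining primary alcohol is oxidised with CrO3 and H2SO4 in acetone/CH2Cl2 at 0 °C → rt to give 24-bromotetracosanoic acid F2. F2 is then cyclised by intramolecular carboxylate alkylation (Cs2CO3, DMF, 80 °C, slow addition to about 2 mM), the established cesium carboxylate macrolactonisation of ω-halo acids, to give 9. The ring is still closed through the C–O bond, but by SN2 displacement instead of dehydrogenation.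

Step 1 is the second risk. The second coupling may stop at the monobromide stage (18-bromooctadecan-1-ol after work-up), reagent 4 may homocouple to dodecane-1,12-diol, and the magnesium dialkoxide of the product may precipitate and trap material. The fallback replaces the Grignard coupling by acetylide alkylation and hydrogenation. It sets out from 2 and comes back to the route at 6. Commercial hex-5-yn-1-ol is doubly deprotonated with nBuLi (2 equiv) in THF/DMPU at −78 → 0 °C to give lithium 6-lithiohex-5-yn-1-olate F3. F3 (2.3 equiv) is C-alkylated at both ends of 2 (0 °C → rt) to give tetracosa-5,19-diyne-1,24-diol F4. Hydrogenation of F4 (H2 1 atm, 10% Pd/C, EtOAc/EtOH, 50 °C) gives 6.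

**Further compounds**
F1 | step 2 | 24-bromotetracosan-1-ol | OCCCCCCCCCCCCCCCCCCCCCCCCBr
F2 | step 2 | 24-bromotetracosanoic acid | OC(=O)CCCCCCCCCCCCCCCCCCCCCCCBr
F3 | step 1 | lithium 6-lithiohex-5-yn-1-olate | [Li]C#CCCCCO[Li]
F4 | step 1 | tetracosa-5,19-diyne-1,24-diol | OCCCCC#CCCCCCCCCCCCCCC#CCCCCO
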